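**Retrosynthetic overview**
1. The last bond made is the primary myristate C–O bond; before it, the Z-enal is revealed by oxidation of a primary allylic alcohol.
2. Key C16–C17 bond: α-selective Barbier-type carbonyl allylation of the ring-bearing (E)-enal 25 with geranylbarium chloride; C16 (R) is then fixed by oxidation and CBS reduction.
3. Both enals come from keto-lactone 17: isopropenyl addition with oxidative transposition gives the ring enal, and lactol homologation with a Wittig reaction gives the side-chain enal.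
4. The C11 quaternary centre comes from a Johnson–Claisen rearrangement, the C10–O bond from iodolactonisation, and C6 from allylation of (R)-carvone.
5. Ring order: the cyclohexane ring is that of (R)-carvone and is never opened; the only ring formed is a temporary cis-fused γ-lactone (step 9), opened again in steps 16–17.

Assumption: iridal numbering is used for positions (C1 aldehyde, C3 ester carbinol, C6/C10/C11 ring stereocentres, C16 side-chain carbinol), and the Z-enal (CHO syn to C6) is taken to be the thermodynamically preferred geometry, as in the natural iridals.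

**Route**

Step 1
Reactants: 1 (R)-(−)-carvone
Product: 3 (5R,6S)-2-methyl-6-(prop-2-en-1-yl)-5-(prop-1-en-2-yl)cyclohex-2-en-1-one, via lithium dienolate 2 (not isolated)
Conditions: LiN(i-Pr)2, THF, −78 °C; then allyl bromide, −78 → 0 °C
Reagents that add atoms: allyl bromide, C=CCBr
Why: Kinetic α′-deprotonation and enolate alkylation with the reactive allylic bromide occur anti to the C5 isopropenyl group, setting C6 trans (the future C6 of the target).

Step 2
Reactants: 3 (5R,6S)-6-allylcarvone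
Product: 4 (5R,6S)-1,2-dimethyl-6-(prop-2-en-1-yl)-5-(prop-1-en-2-yl)cyclohex-2-en-1-ol (C1 epimer mixture)
Conditions: MeLi, Et2O, −78 → 0 °C; H2O
Reagents that add atoms: methyllithium, [Li]C
Why: Hard organolithium 1,2-addition to the enone; the new carbinol configuration is irrelevant because this carbon becomes sp2 in step 5.

Step 3
Reactants: 4 tertiary allylic alcohol
Product: 6 3-[(1S,6R)-2-hydroxy-2,3-dimethyl-6-(prop-1-en-2-yl)cyclohex-3-en-1-yl]propan-1-ol (C2 epimer mixture), via B-alkyldisiamylborane 5 (not isolated)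
Conditions: Sia2BH (2.5 equiv, from BH3·THF and 2-methylbut-2-ene), THF, 0 °C; then NaOH, H2O2, 0 °C → rt
Reagents that add atoms: hydrogen peroxide, OO
Why: Brown hydroboration–oxidation; bulky disiamylborane reacts with the monosubstituted allyl alkene far faster than with the 1,1-disubstituted isopropenyl or the trisubstituted ring alkene, giving the anti-Markovnikov primary alcohol.

Step 4
Reactants: 6 diol
Product: 7 (5R,6S)-1,2-dimethyl-5-(prop-1-en-2-yl)-6-[3-(triisopropylsilyloxy)propyl]cyclohex-2-en-1-ol (C1 epimer mixture)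
Conditions: TIPSCl, imidazole, DMF, 0 °C → rt
Reagents that add atoms: triisopropylsilyl chloride, CC(C)[Si](Cl)(C(C)C)C(C)C
Why: Silyl ether formation is selective for the primary hydroxyl; the tertiary allylic alcohol is too hindered to react.

Step 5
Reactants: 7 silyl ether
Product: 8 (4S,5R)-2,3-dimethyl-5-(prop-1-en-2-yl)-4-[3-(triisopropylsilyloxy)propyl]cyclohex-2-en-1-one
Conditions: pyridinium chlorochromate (C5H5NH[CrO3Cl]), NaOAc, Celite, CH2Cl2, rt
Reagents that add atoms: pyridinium chlorochromate, [O-][Cr](=O)(=O)Cl.c1cc[nH+]cc1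
Why: Babler–Dauben oxidative 1,3-transposition ([3,3] shift of the tertiary allylic chromate ester, then oxidation) gives the transposed tetrasubstituted enone.

Step 6
Reactants: 8 enone
Product: 9 (1S,4S,5R)-2,3-dimethyl-5-(prop-1-en-2-yl)-4-[3-(triisopropylsilyloxy)propyl]cyclohex-2-en-1-ol
Conditions: NaBH4, CeCl3·7H2O, MeOH, −78 → 0 °C
Reagents that add atoms: none
Why: Luche 1,2-reduction; axial hydride delivery gives the pseudo-equatorial alcohol cis to the isopropenyl group, as in carvone → cis-carveol.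

Step 7
Reactants: 9 allylic alcohol
Product: 10 ethyl 2-{(1R,5R,6S)-1,2-dimethyl-5-(prop-1-en-2-yl)-6-[3-(triisopropylsilyloxy)propyl]cyclohex-2-en-1-yl}acetate
Conditions: CH3C(OEt)3, EtCO2H (cat.), sealed tube, 180 °C
Reagents that add atoms: triethyl orthoacetate, CC(OCC)(OCC)OCC
Why: Johnson orthoester Claisen rearrangement; the suprafacial [3,3] shift transfers the carbinol configuration to the new quaternary carbon (C11), on the face of the isopropenyl group and anti to the neighbouring silyloxypropyl chain.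

Step 8
Reactants: 10 ethyl ester
Product: 11 2-{(1R,5R,6S)-1,2-dimethyl-5-(prop-1-en-2-yl)-6-[3-(triisopropylsilyloxy)propyl]cyclohex-2-en-1-yl}acetic acid
Conditions: KOH, MeOH/H2O, reflux; then HCl to pH 3
Reagents that add atoms: potassium hydroxide, [K+].[OH-]
Why: Saponification of the ester; the triisopropylsilyl ether and both alkenes are stable to hot alkali.

Step 9
Reactants: 11 acid
Product: 12 (3aR,4S,5R,7R,7aR)-7-iodo-3a,7a-dimethyl-5-(prop-1-en-2-yl)-4-[3-(triisopropylsilyloxy)propyl]hexahydro-1-benzofuran-2(3H)-one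
Conditions: I2, NaHCO3, MeCN, 0 °C, dark
Reagents that add atoms: iodine, II
Why: Iodolactonisation; 5-exo attack of the carboxylate on the tertiary alkene carbon can only give the cis-fused γ-lactone, so the C10–O bond is set cis to the C11 acetic acid arm (iodine anti).

Step 10
Reactants: 12 iodolactone
Product: 13 (3aR,4S,5R,7aS)-3a,7a-dimethyl-5-(prop-1-en-2-yl)-4-[3-(triisopropylsilyloxy)propyl]hexahydro-1-benzofuran-2(3H)-one
Conditions: Bu3SnH, azobisisobutyronitrile (cat.), toluene, 80 °C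
Reagents that add atoms: none
Why: Radical-chain dehalogenation with tin hydride; cyclisation of the secondary radical onto the isopropenyl group would be 4-exo or 5-endo and does not compete.

Step 11
Reactants: 13 lactone
Product: 15 (3aR,4R,5R,7aS)-3a,7a-dimethyl-2-oxo-4-[3-(triisopropylsilyloxy)propyl]octahydro-1-benzofuran-5-yl acetate, via methoxy hydroperoxide 14 (not isolated)
Conditions: O3, CH2Cl2/MeOH, −78 °C; then Ac2O, Et3N, 4-(dimethylamino)pyridine (cat.), CH2Cl2, 0 → 40 °C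
Reagents that add atoms: ozone, [O-][O+]=O; methanol, CO
Why: Ozonolysis of the only alkene in methanol gives the α-methoxy hydroperoxide, whose peracetate undergoes Criegee rearrangement with C→O migration and retention at the ring carbon.

Step 12
Reactants: 15 acetate
Product: 16 (3aR,4R,5R,7aS)-5-hydroxy-3a,7a-dimethyl-4-[3-(triisopropylsilyloxy)propyl]hexahydro-1-benzofuran-2(3H)-one
Conditions: K2CO3, MeOH, 0 °C → rt
Reagents that add atoms: none
Why: Base-catalysed transesterification removes the secondary acetate; the γ-lactone of the tertiary alcohol survives or recloses on work-up.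

Step 13
Reactants: 16 alcohol
Product: 17 (3aR,4R,7aS)-3a,7a-dimethyl-4-[3-(triisopropylsilyloxy)propyl]tetrahydro-1-benzofuran-2,5(3H,4H)-dione
Conditions: Dess–Martin periodinane, NaHCO3, CH2Cl2, rt
Reagents that add atoms: none
Why: Dess–Martin oxidation under buffered conditions; the α-stereocentre (C6) carries its chain equatorially, so it is also the thermodynamic epimer.

Step 14
Reactants: 17 keto-lactone
Product: 18 (3aR,4R,7aS)-5-hydroxy-3a,7a-dimethyl-5-(prop-1-en-2-yl)-4-[3-(triisopropylsilyloxy)propyl]hexahydro-1-benzofuran-2(3H)-one (C5 epimer mixture)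
Conditions: CH2=C(CH3)MgBr, CeCl3, THF, −78 °C
Reagents that add atoms: isopropenylmagnesium bromide, CC(=C)[Mg]Br
Why: Organocerium 1,2-addition to the hindered, enolisable ketone is faster than attack on the lactone; the carbinol configuration is irrelevant because it is transposed in step 15.

Step 15
Reactants: 18 tertiary allylic alcohol
Product: 19 (2Z)-2-{(3aR,4S,7aS)-3a,7a-dimethyl-2-oxo-4-[3-(triisopropylsilyloxy)propyl]hexahydro-1-benzofuran-5(4H)-ylidene}propanal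
Conditions: pyridinium chlorochromate (C5H5NH[CrO3Cl]), 4 Å MS, CH2Cl2, rt; then I2 (cat.), CH2Cl2, rt
Reagents that add atoms: pyridinium chlorochromate, [O-][Cr](=O)(=O)Cl.c1cc[nH+]cc1
Why: Babler–Dauben oxidative transposition gives the tetrasubstituted enal, and iodine-catalysed equilibration favours the Z isomer, in which the small formyl group rather than the methyl faces the substituted ring carbon (allylic 1,3-strain).

Step 16
Reactants: 19 enal lactone
Product: 20 (3aR,4S,5Z,7aS)-5-(1-hydroxypropan-2-ylidene)-3a,7a-dimethyl-4-[3-(triisopropylsilyloxy)propyl]octahydro-1-benzofuran-2-ol (anomer mixture)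
Conditions: i-Bu2AlH (3.2 equiv), CH2Cl2, −78 °C; KNaC4H4O6 (aq.)
Reagents that add atoms: none
Why: Hydride reduction at −78 °C takes the enal to the allylic alcohol (1,2) and stops the lactone at the lactol stage (stable tetrahedral aluminate); the alkene geometry is now locked.

Step 17
Reactants: 20 lactol
Product: 21 (2Z)-2-{(2S,3R,4S)-4-hydroxy-3-(3-methoxyprop-2-en-1-yl)-3,4-dimethyl-2-[3-(triisopropylsilyloxy)propyl]cyclohexylidene}propan-1-ol (enol ether E/Z mixture)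
Conditions: Ph3P(CH2OMe)Cl, KN(SiMe3)2 (4 equiv), THF, 0 °C → rt
Reagents that add atoms: (methoxymethyl)triphenylphosphonium chloride, COC[P+](c1ccccc1)(c1ccccc1)c1ccccc1.[Cl-]
Why: Wittig olefination of the open hydroxy-aldehyde form of the lactol with the methoxymethylene ylide; a one-carbon homologation that also opens the lactone ring.

Step 18
Reactants: 21 diol
Product: 22 (1S,2R,3S,4Z)-4-[1-(tert-butyldimethylsilyloxy)propan-2-ylidene]-2-(3-methoxyprop-2-en-1-yl)-1,2-dimethyl-3-[3-(triisopropylsilyloxy)propyl]cyclohexan-1-ol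
Conditions: TBSCl, imidazole, CH2Cl2, 0 °C
Reagents that add atoms: tert-butyldimethylsilyl chloride, CC(C)(C)[Si](C)(C)Cl
Why: Silylation is selective for the primary allylic hydroxyl over the hindered tertiary one.

Step 19
Reactants: 22 tertiary alcohol
Product: 23 (1S,2R,3S,4Z)-4-[1-(tert-butyldimethylsilyloxy)propan-2-ylidene]-2-(3-methoxyprop-2-en-1-yl)-1,2-dimethyl-1-(triethylsilyloxy)-3-[3-(triisopropylsilyloxy)propyl]cyclohexane
Conditions: TESOTf, 2,6-lutidine, CH2Cl2, −78 → 0 °C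
Reagents that add atoms: triethylsilyl trifluoromethanesulfonate, CC[Si](CC)(CC)OS(=O)(=O)C(F)(F)F
Why: The silyl triflate silylates even the hindered tertiary alcohol; this prevents lactol formation and oxa-Michael addition later and leaves no acidic proton for the barium reagent.

Step 20
Reactants: 23 enol ether
Product: 24 3-{(1R,2S,3Z,6S)-3-[1-(tert-butyldimethylsilyloxy)propan-2-ylidene]-1,6-dimethyl-6-(triethylsilyloxy)-2-[3-(triisopropylsilyloxy)propyl]cyclohexyl}propanal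
Conditions: Hg(OAc)2, THF/H2O (10:1), 0 °C; then KI (aq.)
Reagents that add atoms: water, O
Why: Oxymercuration-type hydrolysis of the electron-rich enol ether under near-neutral conditions releases the aldehyde without touching the three silyl ethers.

Step 21
Reactants: 24 aldehyde
Product: 25 (2E)-5-{(1R,2S,3Z,6S)-3-[1-(tert-butyldimethylsilyloxy)propan-2-ylidene]-1,6-dimethyl-6-(triethylsilyloxy)-2-[3-(triisopropylsilyloxy)propyl]cyclohexyl}-2-methylpent-2-enal
Conditions: Ph3P=C(CH3)CHO, toluene, 90 °C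
Reagents that add atoms: 2-(triphenylphosphoranylidene)propanal, CC(C=O)=P(c1ccccc1)(c1ccccc1)c1ccccc1
Why: Wittig olefination with a stabilised ylide gives the (E)-trisubstituted enal selectively.

Step 22
Reactants: 25 (E)-enal; 26 geranyl chloride
Product: 28 (3E,7E)-1-{(1R,2S,3Z,6S)-3-[1-(tert-butyldimethylsilyloxy)propan-2-ylidene]-1,6-dimethyl-6-(triethylsilyloxy)-2-[3-(triisopropylsilyloxy)propyl]cyclohexyl}-4,8,12-trimethyltrideca-3,7,11-trien-5-ol (C5 epimer mixture), via geranylbarium chloride 27 (not isolated)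
Conditions: BaI2, Li(C12H10) (lithium biphenylide, stock solution), THF, rt; 26, −78 °C; then 25, −78 °C; H2O
Reagents that add atoms: none
Why: Barbier-type carbonyl allylation with a Yamamoto allylbarium reagent, which adds 1,2 through its α-carbon with retention of the (E)-geranyl geometry; the new carbinol (C16) forms as about 1:1 epimers and is corrected in steps 23–24.

Step 23
Reactants: 28 homoallylic alcohol
Product: 29 (3E,7E)-1-{(1R,2S,3Z,6S)-3-[1-(tert-butyldimethylsilyloxy)propan-2-ylidene]-1,6-dimethyl-6-(triethylsilyloxy)-2-[3-(triisopropylsilyloxy)propyl]cyclohexyl}-4,8,12-trimethyltrideca-3,7,11-trien-5-one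
Conditions: Dess–Martin periodinane, NaHCO3, CH2Cl2, 0 °C
Reagents that add atoms: none
Why: Buffered Dess–Martin oxidation converges both epimers to one enone and keeps the skipped β,γ-alkene out of conjugation.

Step 24
Reactants: 29 enone
Product: 30 (3E,5R,7E)-1-{(1R,2S,3Z,6S)-3-[1-(tert-butyldimethylsilyloxy)propan-2-ylidene]-1,6-dimethyl-6-(triethylsilyloxy)-2-[3-(triisopropylsilyloxy)propyl]cyclohexyl}-4,8,12-trimethyltrideca-3,7,11-trien-5-ol
Conditions: (S)-1-methyl-3,3-diphenyltetrahydro-1H,3H-pyrrolo[1,2-c][1,3,2]oxazaborole (0.2 equiv), catecholborane, toluene, −78 °C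
Reagents that add atoms: none
Why: Corey–Bakshi–Shibata reduction; with the α-methylalkenyl group as the large substituent, the (S)-catalyst delivers hydride to give the (R)-allylic alcohol, and catecholborane does not hydroborate the alkenes.

Step 25
Reactants: 30 (R)-alcohol
Product: 31 (1S,2R,3S,4Z)-2-[(3E,5R,7E)-5-hydroxy-4,8,12-trimethyltrideca-3,7,11-trien-1-yl]-4-(1-hydroxypropan-2-ylidene)-1,2-dimethyl-3-[3-(triisopropylsilyloxy)propyl]cyclohexan-1-ol
Conditions: HF·pyridine, pyridine, THF, 0 °C → rt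
Reagents that add atoms: none
Why: Buffered fluoride desilylation removes the tert-butyldimethylsilyl and triethylsilyl groups, while the much bulkier triisopropylsilyl ether survives.

Step 26
Reactants: 31 triol
Product: 32 (2Z)-2-{(2S,3R,4S)-4-hydroxy-3-[(3E,5R,7E)-5-hydroxy-4,8,12-trimethyltrideca-3,7,11-trien-1-yl]-3,4-dimethyl-2-[3-(triisopropylsilyloxy)propyl]cyclohexylidene}propanal
Conditions: 2,2,6,6-tetramethylpiperidin-1-oxyl (10 mol%), PhI(OAc)2, CH2Cl2, rt
Reagents that add atoms: none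
Why: Oxoammonium-mediated oxidation is selective for the primary allylic alcohol over the secondary allylic and tertiary alcohols and does not isomerise the Z-alkene.

Step 27
Reactants: 32 silyl ether
Product: 33 (2Z)-2-{(2S,3R,4S)-4-hydroxy-3-[(3E,5R,7E)-5-hydroxy-4,8,12-trimethyltrideca-3,7,11-trien-1-yl]-2-(3-hydroxypropyl)-3,4-dimethylcyclohexylidene}propanal
Conditions: Bu4NF, AcOH, THF, 0 °C → rt
Reagents that add atoms: none
Why: Acetic acid-buffered fluoride desilylation frees the primary alcohol without enolising the enal.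

Step 28
Reactants: 33 triol enal; 34 tetradecanoyl chloride
Product: 35 3-{(1S,2R,3S,6Z)-3-hydroxy-2-[(3E,5R,7E)-5-hydroxy-4,8,12-trimethyltrideca-3,7,11-trien-1-yl]-2,3-dimethyl-6-(1-oxopropan-2-ylidene)cyclohexyl}propyl tetradecanoate
Conditions: 2,4,6-collidine, CH2Cl2, −78 → −40 °C
Reagents that add atoms: none
Why: Chemoselective O-acylation with an acid chloride and a hindered pyridine base at low temperature esterifies only the unhindered primary alcohol, leaving the hindered secondary allylic and tertiary alcohols free.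

**Compound list**

1 | (R)-(−)-carvone | CC1=CC[C@H](CC1=O)C(C)=C | starting material
2 | lithium (3R)-6-methyl-3-(prop-1-en-2-yl)cyclohexa-1,5-dien-1-olate (not isolated) | [Li]OC1=C[C@H](C(C)=C)CC=C1C | intermediate
3 | (5R,6S)-2-methyl-6-(prop-2-en-1-yl)-5-(prop-1-en-2-yl)cyclohex-2-en-1-one | C=CC[C@H]1[C@H](C(C)=C)CC=C(C)C1=O | intermediate
4 | (5R,6S)-1,2-dimethyl-6-(prop-2-en-1-yl)-5-(prop-1-en-2-yl)cyclohex-2-en-1-ol (C1 epimers) | C=CC[C@H]1[C@H](C(C)=C)CC=C(C)C1(C)O | intermediate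
5 | B-alkyldisiamylborane from 4, boron on the terminal carbon of the former allyl group (not isolated) | CC(C)C(C)B(CCC[C@H]1[C@H](C(C)=C)CC=C(C)C1(C)O)C(C)C(C)C | intermediate
6 | 3-[(1S,6R)-2-hydroxy-2,3-dimethyl-6-(prop-1-en-2-yl)cyclohex-3-en-1-yl]propan-1-ol (C2 epimers) | OCCC[C@H]1[C@H](C(C)=C)CC=C(C)C1(C)O | intermediate
7 | (5R,6S)-1,2-dimethyl-5-(prop-1-en-2-yl)-6-[3-(triisopropylsilyloxy)propyl]cyclohex-2-en-1-ol (C1 epimers) | CC(C)[Si](C(C)C)(C(C)C)OCCC[C@H]1[C@H](C(C)=C)CC=C(C)C1(C)O | intermediate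
8 | (4S,5R)-2,3-dimethyl-5-(prop-1-en-2-yl)-4-[3-(triisopropylsilyloxy)propyl]cyclohex-2-en-1-one | CC(C)[Si](C(C)C)(C(C)C)OCCC[C@H]1[C@H](C(C)=C)CC(=O)C(C)=C1C | intermediate
9 | (1S,4S,5R)-2,3-dimethyl-5-(prop-1-en-2-yl)-4-[3-(triisopropylsilyloxy)propyl]cyclohex-2-en-1-ol (OH cis to isopropenyl) | CC(C)[Si](C(C)C)(C(C)C)OCCC[C@H]1[C@H](C(C)=C)C[C@H](O)C(C)=C1C | intermediate
10 | ethyl 2-{(1R,5R,6S)-1,2-dimethyl-5-(prop-1-en-2-yl)-6-[3-(triisopropylsilyloxy)propyl]cyclohex-2-en-1-yl}acetate | CC(C)[Si](C(C)C)(C(C)C)OCCC[C@H]1[C@H](C(C)=C)CC=C(C)[C@]1(C)CC(=O)OCC | intermediate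
11 | 2-{(1R,5R,6S)-1,2-dimethyl-5-(prop-1-en-2-yl)-6-[3-(triisopropylsilyloxy)propyl]cyclohex-2-en-1-yl}acetic acid | CC(C)[Si](C(C)C)(C(C)C)OCCC[C@H]1[C@H](C(C)=C)CC=C(C)[C@]1(C)CC(=O)O | intermediate
12 | (3aR,4S,5R,7R,7aR)-7-iodo-3a,7a-dimethyl-5-(prop-1-en-2-yl)-4-[3-(triisopropylsilyloxy)propyl]hexahydro-1-benzofuran-2(3H)-one (cis-fused, I trans to the lactone O) | CC(C)[Si](C(C)C)(C(C)C)OCCC[C@H]1[C@H](C(C)=C)C[C@@H](I)[C@]2(C)OC(=O)C[C@]12C | intermediate
13 | (3aR,4S,5R,7aS)-3a,7a-dimethyl-5-(prop-1-en-2-yl)-4-[3-(triisopropylsilyloxy)propyl]hexahydro-1-benzofuran-2(3H)-one | CC(C)[Si](C(C)C)(C(C)C)OCCC[C@H]1[C@H](C(C)=C)CC[C@]2(C)OC(=O)C[C@]12C | intermediate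
14 | 5-(1-hydroperoxy-1-methoxyethyl) analogue of 13 (not isolated, epimers at the new acetal carbon) | CC(C)[Si](C(C)C)(C(C)C)OCCC[C@H]1[C@H](C(C)(OC)OO)CC[C@]2(C)OC(=O)C[C@]12C | intermediate
15 | (3aR,4R,5R,7aS)-3a,7a-dimethyl-2-oxo-4-[3-(triisopropylsilyloxy)propyl]octahydro-1-benzofuran-5-yl acetate | CC(C)[Si](C(C)C)(C(C)C)OCCC[C@H]1[C@H](OC(C)=O)CC[C@]2(C)OC(=O)C[C@]12C | intermediate
16 | (3aR,4R,5R,7aS)-5-hydroxy-3a,7a-dimethyl-4-[3-(triisopropylsilyloxy)propyl]hexahydro-1-benzofuran-2(3H)-one | CC(C)[Si](C(C)C)(C(C)C)OCCC[C@H]1[C@H](O)CC[C@]2(C)OC(=O)C[C@]12C | intermediate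
17 | (3aR,4R,7aS)-3a,7a-dimethyl-4-[3-(triisopropylsilyloxy)propyl]tetrahydro-1-benzofuran-2,5(3H,4H)-dione | CC(C)[Si](C(C)C)(C(C)C)OCCC[C@H]1C(=O)CC[C@]2(C)OC(=O)C[C@]12C | intermediate
18 | (3aR,4R,7aS)-5-hydroxy-3a,7a-dimethyl-5-(prop-1-en-2-yl)-4-[3-(triisopropylsilyloxy)propyl]hexahydro-1-benzofuran-2(3H)-one (C5 epimers) | CC(C)[Si](C(C)C)(C(C)C)OCCC[C@H]1C(O)(C(C)=C)CC[C@]2(C)OC(=O)C[C@]12C | intermediate
19 | (2Z)-2-{(3aR,4S,7aS)-3a,7a-dimethyl-2-oxo-4-[3-(triisopropylsilyloxy)propyl]hexahydro-1-benzofuran-5(4H)-ylidene}propanal | CC(C)[Si](C(C)C)(C(C)C)OCCC[C@H]1/C(=C(/C)C=O)CC[C@]2(C)OC(=O)C[C@]12C | intermediate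
20 | (3aR,4S,5Z,7aS)-5-(1-hydroxypropan-2-ylidene)-3a,7a-dimethyl-4-[3-(triisopropylsilyloxy)propyl]octahydro-1-benzofuran-2-ol (anomers) | CC(C)[Si](C(C)C)(C(C)C)OCCC[C@H]1/C(=C(/C)CO)CC[C@]2(C)OC(O)C[C@]12C | intermediate
21 | (2Z)-2-{(2S,3R,4S)-4-hydroxy-3-(3-methoxyprop-2-en-1-yl)-3,4-dimethyl-2-[3-(triisopropylsilyloxy)propyl]cyclohexylidene}propan-1-ol (enol ether E/Z mixture) | CC(C)[Si](C(C)C)(C(C)C)OCCC[C@H]1/C(=C(/C)CO)CC[C@](C)(O)[C@]1(C)CC=COC | intermediate
22 | (1S,2R,3S,4Z)-4-[1-(tert-butyldimethylsilyloxy)propan-2-ylidene]-2-(3-methoxyprop-2-en-1-yl)-1,2-dimethyl-3-[3-(triisopropylsilyloxy)propyl]cyclohexan-1-ol | CC(C)[Si](C(C)C)(C(C)C)OCCC[C@H]1/C(=C(/C)CO[Si](C)(C)C(C)(C)C)CC[C@](C)(O)[C@]1(C)CC=COC | intermediate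
23 | (1S,2R,3S,4Z)-4-[1-(tert-butyldimethylsilyloxy)propan-2-ylidene]-2-(3-methoxyprop-2-en-1-yl)-1,2-dimethyl-1-(triethylsilyloxy)-3-[3-(triisopropylsilyloxy)propyl]cyclohexane | CC(C)[Si](C(C)C)(C(C)C)OCCC[C@H]1/C(=C(/C)CO[Si](C)(C)C(C)(C)C)CC[C@](C)(O[Si](CC)(CC)CC)[C@]1(C)CC=COC | intermediate
24 | 3-{(1R,2S,3Z,6S)-3-[1-(tert-butyldimethylsilyloxy)propan-2-ylidene]-1,6-dimethyl-6-(triethylsilyloxy)-2-[3-(triisopropylsilyloxy)propyl]cyclohexyl}propanal | CC(C)[Si](C(C)C)(C(C)C)OCCC[C@H]1/C(=C(/C)CO[Si](C)(C)C(C)(C)C)CC[C@](C)(O[Si](CC)(CC)CC)[C@]1(C)CCC=O | intermediate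
25 | (2E)-5-{(1R,2S,3Z,6S)-3-[1-(tert-butyldimethylsilyloxy)propan-2-ylidene]-1,6-dimethyl-6-(triethylsilyloxy)-2-[3-(triisopropylsilyloxy)propyl]cyclohexyl}-2-methylpent-2-enal | CC(C)[Si](C(C)C)(C(C)C)OCCC[C@H]1/C(=C(/C)CO[Si](C)(C)C(C)(C)C)CC[C@](C)(O[Si](CC)(CC)CC)[C@]1(C)CC/C=C(\C)C=O | intermediate
26 | geranyl chloride, (2E)-1-chloro-3,7-dimethylocta-2,6-diene | ClC/C=C(\C)CCC=C(C)C | starting material
27 | geranylbarium chloride, (2E)-3,7-dimethylocta-2,6-dien-1-ylbarium chloride (not isolated) | Cl[Ba]C/C=C(\C)CCC=C(C)C | intermediate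
28 | (3E,7E)-1-{(1R,2S,3Z,6S)-3-[1-(tert-butyldimethylsilyloxy)propan-2-ylidene]-1,6-dimethyl-6-(triethylsilyloxy)-2-[3-(triisopropylsilyloxy)propyl]cyclohexyl}-4,8,12-trimethyltrideca-3,7,11-trien-5-ol (C5 epimers) | CC(C)[Si](C(C)C)(C(C)C)OCCC[C@H]1/C(=C(/C)CO[Si](C)(C)C(C)(C)C)CC[C@](C)(O[Si](CC)(CC)CC)[C@]1(C)CC/C=C(\C)C(O)C/C=C(\C)CCC=C(C)C | intermediate
29 | (3E,7E)-1-{(1R,2S,3Z,6S)-3-[1-(tert-butyldimethylsilyloxy)propan-2-ylidene]-1,6-dimethyl-6-(triethylsilyloxy)-2-[3-(triisopropylsilyloxy)propyl]cyclohexyl}-4,8,12-trimethyltrideca-3,7,11-trien-5-one | CC(C)[Si](C(C)C)(C(C)C)OCCC[C@H]1/C(=C(/C)CO[Si](C)(C)C(C)(C)C)CC[C@](C)(O[Si](CC)(CC)CC)[C@]1(C)CC/C=C(\C)C(=O)C/C=C(\C)CCC=C(C)C | intermediate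
30 | (3E,5R,7E)-1-{(1R,2S,3Z,6S)-3-[1-(tert-butyldimethylsilyloxy)propan-2-ylidene]-1,6-dimethyl-6-(triethylsilyloxy)-2-[3-(triisopropylsilyloxy)propyl]cyclohexyl}-4,8,12-trimethyltrideca-3,7,11-trien-5-ol | CC(C)[Si](C(C)C)(C(C)C)OCCC[C@H]1/C(=C(/C)CO[Si](C)(C)C(C)(C)C)CC[C@](C)(O[Si](CC)(CC)CC)[C@]1(C)CC/C=C(\C)[C@H](O)C/C=C(\C)CCC=C(C)C | intermediate
31 | (1S,2R,3S,4Z)-2-[(3E,5R,7E)-5-hydroxy-4,8,12-trimethyltrideca-3,7,11-trien-1-yl]-4-(1-hydroxypropan-2-ylidene)-1,2-dimethyl-3-[3-(triisopropylsilyloxy)propyl]cyclohexan-1-ol | CC(C)[Si](C(C)C)(C(C)C)OCCC[C@H]1/C(=C(/C)CO)CC[C@](C)(O)[C@]1(C)CC/C=C(\C)[C@H](O)C/C=C(\C)CCC=C(C)C | intermediate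
32 | (2Z)-2-{(2S,3R,4S)-4-hydroxy-3-[(3E,5R,7E)-5-hydroxy-4,8,12-trimethyltrideca-3,7,11-trien-1-yl]-3,4-dimethyl-2-[3-(triisopropylsilyloxy)propyl]cyclohexylidene}propanal | CC(C)[Si](C(C)C)(C(C)C)OCCC[C@H]1/C(=C(/C)C=O)CC[C@](C)(O)[C@]1(C)CC/C=C(\C)[C@H](O)C/C=C(\C)CCC=C(C)C | intermediate
33 | (2Z)-2-{(2S,3R,4S)-4-hydroxy-3-[(3E,5R,7E)-5-hydroxy-4,8,12-trimethyltrideca-3,7,11-trien-1-yl]-2-(3-hydroxypropyl)-3,4-dimethylcyclohexylidene}propanal | OCCC[C@H]1/C(=C(/C)C=O)CC[C@](C)(O)[C@]1(C)CC/C=C(\C)[C@H](O)C/C=C(\C)CCC=C(C)C | intermediate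
34 | tetradecanoyl (myristoyl) chloride | CCCCCCCCCCCCCC(Cl)=O | starting material
35 | 3-{(1S,2R,3S,6Z)-3-hydroxy-2-[(3E,5R,7E)-5-hydroxy-4,8,12-trimethyltrideca-3,7,11-trien-1-yl]-2,3-dimethyl-6-(1-oxopropan-2-ylidene)cyclohexyl}propyl tetradecanoate (CNP0171467.2) | CCCCCCCCCCCCCC(=O)OCCC[C@H]1/C(=C(/C)C=O)CC[C@](C)(O)[C@]1(C)CC/C=C(\C)[C@H](O)C/C=C(\C)CCC=C(C)C | target

**Step count and risks**

Total step count: 28. Longest linear sequence: 28 steps, from (R)-carvone 1 to 35; geranyl chloride 26 and tetradecanoyl chloride 34 are bought.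

The three steps most likely to fail:

Step 7 (Johnson–Claisen onto a tetrasubstituted alkene at 180 °C; the risks are dehydration to a diene and sluggish rearrangement of the cis-carveol-type conformer). The fallback sets out from 9 and comes back at 11. Alcohol 9 is acetylated (Ac2O, pyridine) to the allylic acetate F1. Deprotonation with LiN(i-Pr)2 and trapping with Me3SiCl (THF, −78 °C) gives the trimethylsilyl ketene acetal F2. This undergoes Ireland–Claisen rearrangement on warming to 25–60 °C, with the same suprafacial chirality transfer, to give the trimethylsilyl ester F3. Aqueous acid work-up then gives acid 11 directly, so an ester-enolate rearrangement at low temperature replaces orthoester exchange and the saponification.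

Step 15 (oxidative transposition of a hindered tertiary carbinol; the risks are the yield and a Z/E ratio that does not equilibrate cleanly). The fallback sets out from 17 and comes back at 20. Ketone 17 undergoes Horner–Wadsworth–Emmons olefination with triethyl 2-phosphonopropionate (NaH, DME, 80 °C). The ethyl (2Z)-2-{(3aR,4S,7aS)-3a,7a-dimethyl-2-oxo-4-[3-(triisopropylsilyloxy)propyl]hexahydro-1-benzofuran-5(4H)-ylidene}propanoate F4 is separated from its E isomer by chromatography. i-Bu2AlH (CH2Cl2, −78 °C) then reduces the ester to the allylic alcohol and the lactone to the lactol in one operation, giving 20; the geometry is fixed by separation of stable esters instead of equilibration of the enal.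

Step 22 (α versus γ regioselectivity and the preparation of activated barium). The fallback sets out from 25 and comes back at 31, and it sets C16 in the C–C bond-forming step. Ethyl tiglate is converted (LiN(i-Pr)2, Me3SiCl) into its trimethylsilyl dienolate, (1-ethoxy-2-methylbuta-1,3-dien-1-yl)oxytrimethylsilane F5. A catalytic enantioselective vinylogous Mukaiyama aldol addition of F5 to 25 follows (SiCl4, i-Pr2NEt, CH2Cl2, −78 °C, with Denmark's (R,R)-N,N'-bis[4,5-dihydro-3,5-dimethyl-4-(3H-dinaphtho[2,1-d:1',2'-f][1,3,2]diazaphosphepin-4-oxide)]-N,N'-dimethylpentane-1,5-diamine, expected to direct Re-face attack; the antipode is used if a pilot run shows the opposite sense). It gives the ethyl (2E,5R,6E)-5-hydroxy-2,6-dimethyl-9-(ring)nona-2,6-dienoate F6. TESOTf with 2,6-lutidine gives its 5-O-triethylsilyl ether F7. i-Bu2AlH gives the primary allylic alcohol F8. CBr4 with PPh3 gives the allylic bromide F9. Alkylation with lithiated (3-methylbut-2-en-1-yl)sulfonylbenzene (n-BuLi, THF, −78 °C) gives the sulfone F10. Reductive desulfonylation with LiBHEt3 and PdCl2(Ph2PCH2CH2CH2PPh2) gives the triene F11, the 16-O-triethylsilyl ether of 30. The conditions of step 25 convert F11 into 31, and steps 23–24 are not needed.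

**Further compounds**

F1 | step 7 | (1S,4S,5R)-2,3-dimethyl-5-(prop-1-en-2-yl)-4-[3-(triisopropylsilyloxy)propyl]cyclohex-2-en-1-yl acetate | CC(C)[Si](C(C)C)(C(C)C)OCCC[C@H]1[C@H](C(C)=C)C[C@H](OC(C)=O)C(C)=C1C
F2 | step 7 | trimethylsilyl ketene acetal of F1, 1-(trimethylsilyloxy)vinyl ether of 9 | CC(C)[Si](C(C)C)(C(C)C)OCCC[C@H]1[C@H](C(C)=C)C[C@H](OC(=C)O[Si](C)(C)C)C(C)=C1C
F3 | step 7 | trimethylsilyl 2-{(1R,5R,6S)-1,2-dimethyl-5-(prop-1-en-2-yl)-6-[3-(triisopropylsilyloxy)propyl]cyclohex-2-en-1-yl}acetate | CC(C)[Si](C(C)C)(C(C)C)OCCC[C@H]1[C@H](C(C)=C)CC=C(C)[C@]1(C)CC(=O)O[Si](C)(C)C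
F4 | step 15 | ethyl (2Z)-2-{(3aR,4S,7aS)-3a,7a-dimethyl-2-oxo-4-[3-(triisopropylsilyloxy)propyl]hexahydro-1-benzofuran-5(4H)-ylidene}propanoate | CC(C)[Si](C(C)C)(C(C)C)OCCC[C@H]1/C(=C(/C)C(=O)OCC)CC[C@]2(C)OC(=O)C[C@]12C
F5 | step 22 | (1-ethoxy-2-methylbuta-1,3-dien-1-yl)oxytrimethylsilane | CCOC(O[Si](C)(C)C)=C(C)C=C
F6 | step 22 | ethyl (2E,5R,6E)-5-hydroxy-2,6-dimethyl-9-(ring)nona-2,6-dienoate, ring = the trisilylated cyclohexyl unit of 25 | CC(C)[Si](C(C)C)(C(C)C)OCCC[C@H]1/C(=C(/C)CO[Si](C)(C)C(C)(C)C)CC[C@](C)(O[Si](CC)(CC)CC)[C@]1(C)CC/C=C(\C)[C@H](O)C/C=C(\C)C(=O)OCC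
F7 | step 22 | 5-O-triethylsilyl ether of F6 | CC(C)[Si](C(C)C)(C(C)C)OCCC[C@H]1/C(=C(/C)CO[Si](C)(C)C(C)(C)C)CC[C@](C)(O[Si](CC)(CC)CC)[C@]1(C)CC/C=C(\C)[C@H](O[Si](CC)(CC)CC)C/C=C(\C)C(=O)OCC
F8 | step 22 | (2E,5R,6E)-2,6-dimethyl-9-(ring)-5-(triethylsilyloxy)nona-2,6-dien-1-ol | CC(C)[Si](C(C)C)(C(C)C)OCCC[C@H]1/C(=C(/C)CO[Si](C)(C)C(C)(C)C)CC[C@](C)(O[Si](CC)(CC)CC)[C@]1(C)CC/C=C(\C)[C@H](O[Si](CC)(CC)CC)C/C=C(\C)CO
F9 | step 22 | (2E,5R,6E)-1-bromo-2,6-dimethyl-9-(ring)-5-(triethylsilyloxy)nona-2,6-diene | CC(C)[Si](C(C)C)(C(C)C)OCCC[C@H]1/C(=C(/C)CO[Si](C)(C)C(C)(C)C)CC[C@](C)(O[Si](CC)(CC)CC)[C@]1(C)CC/C=C(\C)[C@H](O[Si](CC)(CC)CC)C/C=C(\C)CBr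
F10 | step 22 | alkylated prenyl phenyl sulfone, phenylsulfonyl group on C10 of the trideca-3,7,11-triene chain (C10 epimers) | CC(C)[Si](C(C)C)(C(C)C)OCCC[C@H]1/C(=C(/C)CO[Si](C)(C)C(C)(C)C)CC[C@](C)(O[Si](CC)(CC)CC)[C@]1(C)CC/C=C(\C)[C@H](O[Si](CC)(CC)CC)C/C=C(\C)CC(C=C(C)C)S(=O)(=O)c1ccccc1
F11 | step 22 | 16-O-triethylsilyl ether of 30 | CC(C)[Si](C(C)C)(C(C)C)OCCC[C@H]1/C(=C(/C)CO[Si](C)(C)C(C)(C)C)CC[C@](C)(O[Si](CC)(CC)CC)[C@]1(C)CC/C=C(\C)[C@H](O[Si](CC)(CC)CC)C/C=C(\C)CCC=C(C)C
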